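- The winter run carries twice the substrate of the noon run, yet its target ends at 23.7% against 24.8%; what the two share is the charge of first nucleophile, 9.00 mM in winter and 9.00 mM at noon.

| flask | substrate | first nucleophile | solid second nucleophile | remark | time |
|---|---|---|---|---|---|
| noon | 5 mM | 1.8 equiv | 0.70 equiv | run made earlier |  |
| dusk | 20 mM | 1.8 equiv | 0.70 equiv | run made earlier |  |
| winter | 10 mM | 0.90 equiv | 0.70 equiv | run made earlier |  |
| flask | 10 mM | 1.80 equiv | 0.700 equiv |  | 8.0 h |

| run | time / h | target / % | substrate / % |
|---|---|---|---|
| noon | 0.833 | 18.4 | 17.4 |
| noon | 1.33 | 22.4 | 5.8 |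
| noon | 2.00 | 23.9 | 1.0 |
| noon | 4.00 | 24.5 | 0 |
| noon | 6.00 | 24.3 | 0.4 |
| noon | 10.0 | 24.8 | 0 |
| dusk | 1.50 | 51.3 | 4.1 |
| dusk | 3.00 | 53.5 | 0.9 |
| dusk | 5.00 | 53.8 | 0.4 |
| dusk | 6.00 | 54.2 | 0.3 |
| dusk | 8.00 | 54.2 | 0 |
| dusk | 10.0 | 54.6 | 0.6 |
| winter | 0.833 | 18.6 | 17.6 |
| winter | 2.50 | 22.8 | 0.5 |
| winter | 4.00 | 22.8 | 0 |
| winter | 6.00 | 23.7 | 0 |
| winter | 10.0 | 23.7 | 0.3 |

(standard deviation of a reading: 0.3 percentage points)

- given per volume of solution although it is solid: solid second nucleophile
- steps thought possible: second nucleophile + intermediate -> other capture product; solid second nucleophile <-> second nucleophile; first nucleophile + intermediate -> target; intermediate -> solvolysis product; substrate -> intermediate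
- at the start none of the solid second nucleophile is in solution

* the target standing at 8.0 h, as a percentage of the substrate charged
* the change that raises the amount of target at 8.0 h, in percent of the substrate charged most ("none" if none brings more than 2 percentage points) (amber / violet / blue / none)
* amount of target at 8.0 h, in percent of the substrate charged, after amber

- amber: doubling the dissolution coefficient of the solid second nucleophile, all else as stated
- violet: doubling the solubility of the solid second nucleophile, all else as stated
- blue: doubling the amount of first nucleophile, all else as stated

- Substrate in the noon run reads a half-life of 0.330 h, so 8.0 h is long against it, and the target stays level from 4.00 h to 10.0 h: I am asked for a final share, not a rate.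
- I take the share of target as [first nucleophile]/([first nucleophile]+c), with [first nucleophile] the midpoint between charge and what remains after the target has formed.
- The last readings give c as 25.4 mM at noon, 25.2 mM in winter and 25.4 mM at dusk, while the solid charge goes from 3.50 mM to 14.0 mM.
- So I carry 25.3 mM, the crossing concentration: the [first nucleophile] at which target and solvolysis product form equally fast, a selectivity factor in concentration units.
- The flask charges 18.0 mM, below the crossing. Repeating the midpoint gives target of 4.15 mM, 3.86 mM, then 3.88 mM, so I say 38.8%.
- Blue reckons to 56.6%, a gain of 18 percentage points, so I name blue; amber I leave at my flask number, but that is an assumption which these readings do not test.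
- The forecast gives 38.5% (37.3% to 39.7%), blue as best and 38.3% after amber (35.5% to 39.5%), slightly under my number, holding that “the second nucleophile matters little”.
- The flask gives 38.3%, with blue best at 18 points, and 38.1% after amber.

    second nucleophile + intermediate → other capture product (k = 750 /M/h)
    solid second nucleophile ⇌ second nucleophile, rate k2*(cs2 - [second nucleophile]) while solid is left; crystals form when [second nucleophile] > cs2 (solubility = 0.920 mM, k = 0.0880 /h)
    first nucleophile + intermediate → target (k = 210 /M/h)
    intermediate → solvolysis product (k = 5.40 /h)
    substrate → intermediate (k = 2.10 /h)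

- At 8.00 h the flask holds 38.3% target against 61.4% solvolysis product, and other capture product holds 0.318%. With 78.7% of its first nucleophile left, its midpoint is 16.1 mM, below the crossing. The neighbour with 25 mM of substrate charges 45.0 mM; the same rounds give 16.0 mM, 14.8 mM, then 14.9 mM, which is 59.6%, with a midpoint of 37.5 mM, above the crossing. Target and solvolysis product stand level at 16.7 mM of substrate, and the neighbour holds 59.0% target against 40.8% solvolysis product.

Readings and results are simulated with constants of no real substance, noise included.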